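**Retrosynthetic overview**
1. Bought pieces: 2',6'-dihydroxyacetophenone 1, 6-bromohex-1-ene 2 and 4-allylcatechol 3. No ring is constructed; all four benzene rings come from 1 and 3.
2. Ketone arm: the trilithium trianion 4 of 1 is C-alkylated by 2 to give octenone 5.
3. Chain completion: cross-metathesis of 5 with 3 gives alkene 6, hydrogenated in the same flask to the monomer malabaricone C 7.
4. Key disconnection, the biaryl bond (made last): half of 7 is oxidised to o-quinone 8, whose ring carbons are acceptors instead of donors (an enolonium-type synthon of the catechol). Unoxidised 7 adds through a ring carbon, so two carbons that are both nucleophilic in the catechol are joined, giving target 9.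

Assumption: the target has no stereocentre and its biaryl axis carries only two ortho substituents (one OH, one CH2), so it is not configurationally stable; the compound is treated as achiral and no stereocontrol is needed.

**Step 1**
Reactants: 1 2',6'-dihydroxyacetophenone (1.2 equiv); 2 6-bromohex-1-ene (1.0 equiv)
Product: 5 1-(2,6-dihydroxyphenyl)oct-7-en-1-one, via trilithium trianion 4 (not isolated)
Conditions: LiN(iPr)2 (3.7 equiv), THF–DMPU (5:1), −78 → 0 °C, 1 h; then 2, 0 °C → rt, 12 h; 1 M HCl quench
Reagents that add atoms: none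
Why: Polyanion C-alkylation, in which the last-formed and most basic site (the enolate carbon) is far more nucleophilic than the two lithium phenoxides and displaces the primary bromide by SN2, while the small excess of trianion suppresses dialkylation.

**Step 2**
Reactants: 5 1-(2,6-dihydroxyphenyl)oct-7-en-1-one (1.0 equiv); 3 4-allylbenzene-1,2-diol (3 equiv)
Product: 7 malabaricone C [1-(2,6-dihydroxyphenyl)-9-(3,4-dihydroxyphenyl)nonan-1-one], via cross-metathesis alkene 6 (not isolated)
Conditions: second-generation Hoveyda–Grubbs catalyst RuCl2(H2IMes)(=CH-C6H4-2-OiPr) (3 mol %), AcOH (10 mol %), EtOAc, 50 °C, 6 h, N2 sweep; then Pd/C (10 wt % Pd, 5 mol %), H2 (1 atm), rt, 4 h, same flask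
Reagents that add atoms: none
Why: Olefin cross-metathesis of two unhindered terminal alkenes is driven by loss of ethylene and biased to the hetero-product by the excess of the cheap partner, and Pd/C hydrogenation then saturates the E/Z mixture without touching the hydrogen-bonded aryl ketone, so no stereochemical issue remains.

**Step 3**
Reactants: 7 malabaricone C (two molecules per molecule of product: one is oxidised, one acts as donor)
Product: 9 9,9'-(2,3,4',5'-tetrahydroxy[1,1'-biphenyl]-2',5-diyl)bis[1-(2,6-dihydroxyphenyl)nonan-1-one], via malabaricone C o-quinone 8 (not isolated)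
Conditions: o-chloranil (0.50 equiv, in CH2Cl2, added over 2 h), 1,1,1,3,3,3-hexafluoropropan-2-ol (HFIP)–CH2Cl2 (1:1), 0.2 M in 7, −20 °C → rt, argon, dark
Reagents that add atoms: none
Why: Proposed new method: o-chloranil takes two electrons from half of 7 to give o-quinone 8, in which C6 (the CH next to C1=O and meta to the chain, the delta terminus of the O=C2–C3=C4–C5=C6 dienone) has become an acceptor, so this ring carbon reacts with reversed polarity as an enolonium-type synthon; the most nucleophilic carbon of unoxidised 7 (the CH para to OH and ortho to the chain) adds to it in HFIP, which activates the quinone by hydrogen bonding, and enolisation restores both catechols, while the acylresorcinol rings, whose oxygen lone pairs are tied up by the ketone, are poorer donors; the alternative polar pairing (1,4-addition to C5 of 8 by the CH ortho to OH of 7) gives the same constitution, and the closest known reactions are the quinone–catechol dehydrodimerisation of 4-alkylcatechols to biphenyltetrols, the 1,6-addition of thiols to 4-alkyl-o-quinones at this same carbon and the HFIP-promoted arylation of quinone monoacetals by phenols; no stereocentre is formed.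

**Compound list**
1 | 2',6'-dihydroxyacetophenone | CC(=O)c1c(O)cccc1O | starting material
2 | 6-bromohex-1-ene | BrCCCCC=C | starting material
3 | 4-allylbenzene-1,2-diol (4-allylcatechol) | C=CCc1ccc(O)c(O)c1 | starting material
4 | trilithium trianion of 1 (enolate bis-phenoxide) | [Li+].[Li+].[Li+].C=C([O-])c1c([O-])cccc1[O-] | intermediate
5 | 1-(2,6-dihydroxyphenyl)oct-7-en-1-one | C=CCCCCCC(=O)c1c(O)cccc1O | intermediate
6 | 1-(2,6-dihydroxyphenyl)-9-(3,4-dihydroxyphenyl)non-7-en-1-one (E/Z mixture, E drawn) | O=C(CCCCC/C=C/Cc1ccc(O)c(O)c1)c1c(O)cccc1O | intermediate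
7 | malabaricone C, 1-(2,6-dihydroxyphenyl)-9-(3,4-dihydroxyphenyl)nonan-1-one | O=C(CCCCCCCCc1ccc(O)c(O)c1)c1c(O)cccc1O | intermediate
8 | 4-[9-(2,6-dihydroxyphenyl)-9-oxononyl]cyclohexa-3,5-diene-1,2-dione (o-quinone of 7) | O=C(CCCCCCCCC1=CC(=O)C(=O)C=C1)c1c(O)cccc1O | intermediate
9 | 9,9'-(2,3,4',5'-tetrahydroxy[1,1'-biphenyl]-2',5-diyl)bis[1-(2,6-dihydroxyphenyl)nonan-1-one] (achiral) | O=C(CCCCCCCCc1cc(O)c(O)c(-c2cc(O)c(O)cc2CCCCCCCCC(=O)c2c(O)cccc2O)c1)c1c(O)cccc1O | target

**Total step count:** 3. **Longest linear sequence:** 3 steps (1 → 5 → 7 → 9).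

**Steps most likely to fail**

Step 3 (highest risk). Three things can go wrong:
- Regiochemistry: 9 is the unsymmetrical dehydrodimer. The symmetrical 2,2'-dialkyl isomer (bond between two carbons that are both ortho to a chain) and C–O coupled diaryl ethers can also form.
- Chemoselectivity: the acylresorcinol rings may compete as donors.
- Over-oxidation: 9 is more easily oxidised than 7, so redox exchange with 8 can lead to oligomers or dibenzofurans. Keeping the oxidant at or below half an equivalent, adding it slowly and recycling unreacted 7 limits this.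

The fallback is a programmed cross-coupling in which each ring carries its own handle; it sets out from 2 and 3 and comes back to the route at 9. Cross-metathesis of 3 with 2 (same Ru catalyst, EtOAc) gives (E/Z)-4-(7-bromohept-2-en-1-yl)benzene-1,2-diol F1, which is hydrogenated in the same flask (Pd/C, H2, neutral EtOAc) to 4-(7-bromoheptyl)benzene-1,2-diol F2. This is tied up with 2,2-dimethoxypropane and TsOH as the acetonide 5-(7-bromoheptyl)-2,2-dimethyl-1,3-benzodioxole F3. F3 is then functionalised in two orthogonal ways. NBS in MeCN brominates para to oxygen and ortho to the chain, giving 5-bromo-6-(7-bromoheptyl)-2,2-dimethyl-1,3-benzodioxole F4 (ring B handle). Ir-catalysed C–H borylation ([Ir(OMe)(cod)]2, 4,4'-di-tert-butyl-2,2'-bipyridine, B2pin2) goes to the only CH that is ortho to a dioxole oxygen and not flanked by the chain, giving 2-[6-(7-bromoheptyl)-2,2-dimethyl-1,3-benzodioxol-4-yl]-4,4,5,5-tetramethyl-1,3,2-dioxaborolane F5 (ring A handle). Suzuki–Miyaura coupling of F4 with F5 (Pd(dppf)Cl2, K3PO4, dioxane–water; the aryl bromide reacts, the primary alkyl bromides do not) gives 6-(7-bromoheptyl)-4-[6-(7-bromoheptyl)-2,2-dimethyl-1,3-benzodioxol-5-yl]-2,2-dimethyl-1,3-benzodioxole F6. Both bromides are displaced by an excess of trianion 4 (THF–DMPU, NH4Cl quench) to give the bis-acetonide of the target F7, and aqueous TFA removes both acetonides to give 9.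

Step 1 (second). The trilithium trianion may be poorly soluble and sluggish toward a primary bromide, and O-alkylation or dialkylation can compete. The fallback gives up the unprotected polyanion for a masked mono-enolate; it sets out from 1 and comes back at 5. Compound 1 is converted with NaH and MOMCl in DMF into 1-[2,6-bis(methoxymethoxy)phenyl]ethan-1-one F8. Deprotonation with LiN(iPr)2 in THF–DMPU at −78 °C gives the lithium enolate of the bis-MOM ketone F9, which is alkylated with 2 to 1-[2,6-bis(methoxymethoxy)phenyl]oct-7-en-1-one F10. HCl in MeOH removes both acetals and gives 5.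

Step 2 (third). The free catechol may slow the Ru catalyst, Ru hydrides can move the allyl double bond into conjugation or walk the chain alkene (giving chain-shortened homologues), and homodimers lower the yield. The fallback masks the catechol before metathesis; it sets out from 3 and comes back at 7. Compound 3 is acetylated (Ac2O, pyridine) to 4-allyl-1,2-phenylene diacetate F11. Cross-metathesis with 5 under the same Ru catalyst gives 4-[9-(2,6-dihydroxyphenyl)-9-oxonon-2-en-1-yl]-1,2-phenylene diacetate F12, which is hydrogenated in the same flask (Pd/C, H2) to 4-[9-(2,6-dihydroxyphenyl)-9-oxononyl]-1,2-phenylene diacetate F13. Methanolysis with HCl in MeOH under argon gives 7.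

**Further compounds**
F1 | step 3 | (E/Z)-4-(7-bromohept-2-en-1-yl)benzene-1,2-diol (E drawn) | BrCCCC/C=C/Cc1ccc(O)c(O)c1
F2 | step 3 | 4-(7-bromoheptyl)benzene-1,2-diol | BrCCCCCCCc1ccc(O)c(O)c1
F3 | step 3 | 5-(7-bromoheptyl)-2,2-dimethyl-1,3-benzodioxole | BrCCCCCCCc1ccc2OC(C)(C)Oc2c1
F4 | step 3 | 5-bromo-6-(7-bromoheptyl)-2,2-dimethyl-1,3-benzodioxole | BrCCCCCCCc1cc2OC(C)(C)Oc2cc1Br
F5 | step 3 | 2-[6-(7-bromoheptyl)-2,2-dimethyl-1,3-benzodioxol-4-yl]-4,4,5,5-tetramethyl-1,3,2-dioxaborolane | BrCCCCCCCc1cc(B2OC(C)(C)C(C)(C)O2)c2OC(C)(C)Oc2c1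
F6 | step 3 | 6-(7-bromoheptyl)-4-[6-(7-bromoheptyl)-2,2-dimethyl-1,3-benzodioxol-5-yl]-2,2-dimethyl-1,3-benzodioxole | BrCCCCCCCc1cc(-c2cc3OC(C)(C)Oc3cc2CCCCCCCBr)c2OC(C)(C)Oc2c1
F7 | step 3 | bis-acetonide of 9 | O=C(CCCCCCCCc1cc(-c2cc3OC(C)(C)Oc3cc2CCCCCCCCC(=O)c2c(O)cccc2O)c2OC(C)(C)Oc2c1)c1c(O)cccc1O
F8 | step 1 | 1-[2,6-bis(methoxymethoxy)phenyl]ethan-1-one | CC(=O)c1c(OCOC)cccc1OCOC
F9 | step 1 | lithium enolate of F8 | [Li+].C=C([O-])c1c(OCOC)cccc1OCOC
F10 | step 1 | 1-[2,6-bis(methoxymethoxy)phenyl]oct-7-en-1-one | C=CCCCCCC(=O)c1c(OCOC)cccc1OCOC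
F11 | step 2 | 4-allyl-1,2-phenylene diacetate | C=CCc1ccc(OC(C)=O)c(OC(C)=O)c1
F12 | step 2 | 4-[9-(2,6-dihydroxyphenyl)-9-oxonon-2-en-1-yl]-1,2-phenylene diacetate (E/Z mixture, E drawn) | CC(=O)Oc1ccc(C/C=C/CCCCCC(=O)c2c(O)cccc2O)cc1OC(C)=O
F13 | step 2 | 4-[9-(2,6-dihydroxyphenyl)-9-oxononyl]-1,2-phenylene diacetate | CC(=O)Oc1ccc(CCCCCCCCC(=O)c2c(O)cccc2O)cc1OC(C)=O
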